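The disconnection traces the cyclopentane ring (C1–C5) back to a cyclobutanol by undoing the C4–C5 bond. The key step exploits the spiro carbon C5. C5 is α to the oxygen-bearing C1 and is also one end of the C5–C6=C7 allyl unit of the cyclohexene ring. A silylated 1-(cyclohexenyl)cyclobutanol, made from (+)-dihydrocarvone and cyclobutanone, is protonated at its remote isopropenyl group. The charge moves to C5 and one cyclobutane carbon shifts. This gives the spiro[4.5]decadienyl silyl enol ether with C5 and the C6=C7 alkene in place. A three-component o-quinone methide cycloaddition, C2 methylation, reductive chroman closure and double formylation complete the target.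

Key step: step 3

Atom labels: the terpene atoms are numbered as in spiro[4.5]decane. C1 = OCH, C2 = C(CH3), C3/C4 = CH2, C5 = spiro carbon, C6=C7(iPr), C8/C9 = CH2, C10 = CH(CH3). C1' is the benzylic CH that carries the isobutyl group.

Assumption: commercial (+)-dihydrocarvone contains its C2 epimer. Only the (2R,5R) isomer is drawn. The epimer is taken to be removed by crystallisation of 3 and chromatography of 7, because after step 3 it would lead into the enantiomeric series.

Step 1
Reactants: 1 (+)-dihydrocarvone, (2R,5R)-2-methyl-5-(prop-1-en-2-yl)cyclohexan-1-one; 2 2,4,6-tri(propan-2-yl)benzenesulfonohydrazide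
Product: 3 (E)-N'-[(2R,5R)-2-methyl-5-(prop-1-en-2-yl)cyclohexylidene]-2,4,6-tri(propan-2-yl)benzenesulfonohydrazide
Conditions: MeCN, cat. HCl, rt; recrystallisation
Reagents that add atoms: none
Why: Acid-catalysed hydrazone condensation in which the only epimerisable centre (the methyl-bearing carbon, later C10) stays in the favoured trans-diequatorial arrangement, and the crystalline product should allow removal of the epimer.

Step 2
Reactants: 3 trisylhydrazone; 4 cyclobutanone
Product: 7 triethyl({1-[(3R,6R)-6-methyl-3-(prop-1-en-2-yl)cyclohex-1-en-1-yl]cyclobutyl}oxy)silane, via vinyllithium 5 (not isolated), via lithium alkoxide 6 (not isolated)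
Conditions: n-BuLi (2.1 equiv), TMEDA, THF, −78 → 0 °C; 4, −78 °C; TESCl, cat. DMAP, −78 °C → rt; H2O
Reagents that add atoms: chlorotriethylsilane, CC[Si](Cl)(CC)CC
Why: Shapiro reaction, in which deprotonation at the less substituted CH2 and loss of sulfinate and N2 give 5, this adds 1,2 to cyclobutanone, and alkoxide 6 is capped in the same flask so that the tertiary allylic C–O bond can survive the acid of step 3; both stereocentres are untouched.

Step 3
Reactants: 7 silylated 1-(cyclohexenyl)cyclobutanol
Product: 10 triethyl{[(5R,10R)-10-methyl-7-(propan-2-yl)spiro[4.5]deca-1,6-dien-1-yl]oxy}silane, via allyl cation 8 (not isolated), via silyloxocarbenium ion 9 (not isolated)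
Conditions: HNTf2 (1.0 equiv), CH2Cl2, −78 °C; then Et3N, −78 → 0 °C
Reagents that add atoms: none
Why: One equivalent of strong acid protonates the unhindered isopropenyl group, a 1,2-hydride shift from C7 gives the doubly tertiary allyl cation 8 (C5–C6–C7), one of the two equivalent cyclobutane CH2 groups (the future C4) migrates from the carbinol carbon C1 to C5 to give 9, and Et3N removes H-2, the only α-hydrogen, so that the silyl group stays on the same oxygen throughout. The closest known reaction type is the acid-induced semipinacol (Wagner–Meerwein) ring expansion of 1-alkenylcyclobutanol derivatives to α-quaternary cyclopentanones, followed by soft enolisation as with silyl triflate and amine. No ring is closed from an open chain: ring C1–C5 arises from the four-membered ring by a suprafacial 1,2-alkyl shift, driven by release of ring strain and formation of the C=O+ bond, and the six-membered ring is carried through. C5 is the only new stereocentre: A(1,2) strain with the bulky siloxycyclobutyl group holds the C10 methyl group pseudoaxial, so C4 bonds to C5 on the opposite face and C1 ends cis to that methyl group (5R), while the stereocentre at C7 is erased. The step needs protonation at the isopropenyl group rather than at the ring alkene or the oxygen, which the inductive and steric shielding by the siloxy group should secure, and it needs the shift to outrun loss of H-10 from 8. Because each molecule consumes its proton and stores the charge as 9, no free Brønsted acid is left to move the new C6=C7 double bond.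

Step 4
Reactants: 11 2,4,6-trihydroxybenzaldehyde
Product: 12 2-hydroxy-4,6-bis(methoxymethoxy)benzaldehyde
Conditions: MOMCl (2.1 equiv), iPr2NEt, CH2Cl2, 0 °C
Reagents that add atoms: chloromethyl methyl ether, COCCl
Why: Selective O-alkylation (Williamson type), in which the last ortho OH is held back by its hydrogen bond to the formyl oxygen.

Step 5
Reactants: 12 bis-MOM aldehyde
Product: 13 tert-butyl 2-formyl-3,5-bis(methoxymethoxy)phenyl carbonate
Conditions: Boc2O, cat. DMAP, CH2Cl2, rt
Reagents that add atoms: di-tert-butyl dicarbonate, CC(C)(C)OC(=O)OC(=O)OC(C)(C)C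
Why: DMAP-catalysed O-acylation of the remaining phenol installs the trigger for low-temperature o-quinone methide formation.

Step 6
Reactants: 10 silyl enol ether; 13 O-Boc aldehyde; 14 isobutylmagnesium bromide
Product: 17 (2R,5R,10R)-2-{(1R)-1-[2-hydroxy-4,6-bis(methoxymethoxy)phenyl]-3-methylbutyl}-10-methyl-7-(propan-2-yl)spiro[4.5]dec-6-en-1-one (drawn in the open keto-phenol form), via o-quinone methide 15 (not isolated), via silyl ketal 16 (not isolated)
Conditions: 14 added to 13 + 10, Et2O–toluene, −78 °C → rt; then AcOH–THF–H2O, rt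
Reagents that add atoms: none
Why: Grignard 1,2-addition, O-to-O Boc migration and loss of tert-butyl carbonate release the (E)-o-quinone methide 15, which undergoes an inverse-electron-demand hetero-Diels–Alder reaction with the electron-rich C1=C2 bond of 10 (C1' to the nucleophilic C2, O to C1) on the face next to the flat C6–H and away from C10 and its methyl group, with the siloxy group endo and the spiro ring exo, and this sets C1' (R); mild acid then opens ketal 16 to 17, whose C2 configuration is of no consequence.

Step 7
Reactants: 17 keto phenol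
Product: 18 (2S,5R,10R)-2-{(1S)-1-[2-hydroxy-4,6-bis(methoxymethoxy)phenyl]-3-methylbutyl}-2,10-dimethyl-7-(propan-2-yl)spiro[4.5]dec-6-en-1-one (same spatial arrangement at C1'; the descriptor changes by CIP priority only)
Conditions: LDA (commercial, 2.2 equiv), THF, −78 → 0 °C; MeI (1.1 equiv), −78 → −20 °C; H2O
Reagents that add atoms: iodomethane, CI
Why: Alkylation after double deprotonation takes place at the more basic carbon site C2, the only enolisable position; with H-1' eclipsing the enolate C–O bond (A(1,3) strain) the aryl group covers the C10 face, so MeI enters from the C6 face, which the spiro ring also leaves more open, and the quaternary C2 (S) forms with its methyl group syn to C6.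

Step 8
Reactants: 18 α-methyl keto phenol
Product: 19 chroman-5,7-diol, the target without its two formyl groups, (1R,2S,5R,10R,1'R)
Conditions: Et3SiH (excess), TFA–CH2Cl2 (1:5), −10 → 0 °C
Reagents that add atoms: none
Why: Ionic hydrogenation in the sense of a reductive etherification: TFA cleaves both aryl MOM acetals (the methoxymethyl cation is reduced to dimethyl ether), an ortho OH adds to the activated C1 carbonyl from the C10 side where C1' already sits, and the silane delivers hydride to the cationic C1 from the face of the C2 methyl group and C6–H, which gives the cis-fused chroman with (1R) configuration, while dilution and low temperature keep the hindered C6=C7 alkene out of the slower alkene hydrogenation.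

Step 9
Reactants: 19 chroman-5,7-diol
Product: 21 CNP0121396.1, (1R,2S,5R,10R,1'R), via bis(iminium) salt 20 (not isolated)
Conditions: POCl3, DMF, EtOAc, 0 °C → rt; then H2O
Reagents that add atoms: N,N-dimethylformamide, CN(C)C=O; water, O
Why: Double Vilsmeier–Haack formylation, in which the two remaining aromatic CH positions are each ortho/para to three oxygen donors and take up one chloroiminium unit each, and water hydrolyses 20 to the dialdehyde without touching any stereocentre.

Compound list
1 | (+)-dihydrocarvone, (2R,5R)-2-methyl-5-(prop-1-en-2-yl)cyclohexan-1-one | O=C1C[C@H](C(C)=C)CC[C@H]1C | starting material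
2 | 2,4,6-tri(propan-2-yl)benzenesulfonohydrazide | CC(C)c1cc(C(C)C)c(S(=O)(=O)NN)c(C(C)C)c1 | starting material
3 | (E)-trisylhydrazone of 1 | CC(C)c1cc(C(C)C)c(S(=O)(=O)N/N=C2\C[C@H](C(C)=C)CC[C@H]2C)c(C(C)C)c1 | intermediate
4 | cyclobutanone | O=C1CCC1 | starting material
5 | [(3R,6R)-6-methyl-3-(prop-1-en-2-yl)cyclohex-1-en-1-yl]lithium | [Li]C1=C[C@H](C(C)=C)CC[C@H]1C | intermediate
6 | lithium 1-[(3R,6R)-6-methyl-3-(prop-1-en-2-yl)cyclohex-1-en-1-yl]cyclobutan-1-olate | [Li+].[O-]C1(CCC1)C2=C[C@H](C(C)=C)CC[C@H]2C | intermediate
7 | triethyl({1-[(3R,6R)-6-methyl-3-(prop-1-en-2-yl)cyclohex-1-en-1-yl]cyclobutyl}oxy)silane | CC[Si](CC)(CC)OC1(CCC1)C2=C[C@H](C(C)=C)CC[C@H]2C | intermediate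
8 | (6R)-6-methyl-3-(propan-2-yl)-1-[1-(triethylsilyloxy)cyclobutyl]cyclohex-2-en-1-ylium bis(trifluoromethanesulfonyl)imide | CC[Si](CC)(CC)OC1(CCC1)[C+]2C=C(C(C)C)CC[C@H]2C.O=S(=O)([N-]S(=O)(=O)C(F)(F)F)C(F)(F)F | intermediate
9 | O-triethylsilyl oxocarbenium bis(trifluoromethanesulfonyl)imide of (5R,10R)-10-methyl-7-(propan-2-yl)spiro[4.5]dec-6-en-1-one | CC[Si](CC)(CC)[O+]=C1CCC[C@@]12C=C(C(C)C)CC[C@H]2C.O=S(=O)([N-]S(=O)(=O)C(F)(F)F)C(F)(F)F | intermediate
10 | triethyl{[(5R,10R)-10-methyl-7-(propan-2-yl)spiro[4.5]deca-1,6-dien-1-yl]oxy}silane | CC[Si](CC)(CC)OC1=CCC[C@@]12C=C(C(C)C)CC[C@H]2C | intermediate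
11 | 2,4,6-trihydroxybenzaldehyde | O=Cc1c(O)cc(O)cc1O | starting material
12 | 2-hydroxy-4,6-bis(methoxymethoxy)benzaldehyde | O=Cc1c(O)cc(OCOC)cc1OCOC | intermediate
13 | tert-butyl 2-formyl-3,5-bis(methoxymethoxy)phenyl carbonate | O=Cc1c(OC(=O)OC(C)(C)C)cc(OCOC)cc1OCOC | intermediate
14 | isobutylmagnesium bromide | CC(C)C[Mg]Br | starting material
15 | (6E)-3,5-bis(methoxymethoxy)-6-(3-methylbutylidene)cyclohexa-2,4-dien-1-one | CC(C)C/C=C1/C(=O)C=C(OCOC)C=C1OCOC | intermediate
16 | hetero-Diels–Alder adduct, cis-fused chroman ketal with OSiEt3 on C1 and H on C2, pyran ring on the C6 face | CC(C)C[C@H]1c2c(OCOC)cc(OCOC)cc2O[C@@]2(O[Si](CC)(CC)CC)[C@@H]1CC[C@@]21C=C(C(C)C)CC[C@H]1C | intermediate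
17 | (2R,5R,10R)-2-{(1R)-1-[2-hydroxy-4,6-bis(methoxymethoxy)phenyl]-3-methylbutyl}-10-methyl-7-(propan-2-yl)spiro[4.5]dec-6-en-1-one | CC(C)C[C@H]([C@H]1CC[C@]2(C1=O)C=C(C(C)C)CC[C@H]2C)c1c(O)cc(OCOC)cc1OCOC | intermediate
18 | (2S,5R,10R)-2-{(1S)-1-[2-hydroxy-4,6-bis(methoxymethoxy)phenyl]-3-methylbutyl}-2,10-dimethyl-7-(propan-2-yl)spiro[4.5]dec-6-en-1-one | CC(C)C[C@H]([C@]1(C)CC[C@]2(C1=O)C=C(C(C)C)CC[C@H]2C)c1c(O)cc(OCOC)cc1OCOC | intermediate
19 | chroman-5,7-diol, target without the two formyl groups, (1R,2S,5R,10R,1'R) | CC(C)C[C@H]1c2c(O)cc(O)cc2O[C@@H]2[C@@]1(C)CC[C@@]21C=C(C(C)C)CC[C@H]1C | intermediate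
20 | bis(N,N-dimethyliminium) dichloride of the target | CC(C)C[C@H]1c2c(O)c(C=[N+](C)C)c(O)c(C=[N+](C)C)c2O[C@@H]2[C@@]1(C)CC[C@@]21C=C(C(C)C)CC[C@H]1C.[Cl-].[Cl-] | intermediate
21 | CNP0121396.1, (1R,2S,5R,10R,1'R) | CC(C)C[C@H]1c2c(O)c(C=O)c(O)c(C=O)c2O[C@@H]2[C@@]1(C)CC[C@@]21C=C(C(C)C)CC[C@H]1C | target

Total step count: 9. Longest linear sequence: 7 (steps 1, 2, 3, 6, 7, 8, 9).

Steps most likely to fail

Step 3. Three processes could compete. Protonation may occur at the ring alkene, which gives ring expansion without transposition of the double bond. Protonation may occur at the silyl ether oxygen, which ionises the tertiary allylic C–O bond. Proton loss from C10 of cation 8 would erode the configuration. The fallback sets out from 7 and separates the two events. A cobalt-hydride hydrogen-atom-transfer isomerisation (Co(salen) catalyst, PhSiH3, benzene, rt) moves the isopropenyl double bond into conjugation under neutral conditions. This gives the conjugated dienyl silyl ether F1. A weak acid (camphorsulfonic acid, CH2Cl2, −20 °C) should then protonate only the electron-rich diene terminus. The same 1,2-shift and an aqueous work-up give the spiro ketone F2. LDA and TESCl bring the route back to 10.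

Step 6. The o-quinone methide may be consumed by self-condensation or by a second Grignard addition faster than it finds the hindered dienophile. The facial or endo/exo selectivity of the cycloaddition may also be poor. The fallback sets out from 10, which fluoride (TBAF, THF) cleaves to the spiro ketone F2. A Claisen–Schmidt condensation of this ketone with aldehyde 12 (KOH, EtOH) gives the (E)-arylidene ketone F3. A 1,4-addition of an isobutyl cuprate (iBu2CuLi in excess, TMSCl, THF, −78 °C) on the C6 face then comes back to the route at 17. C1' epimers would be separated at this stage.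

Step 8. The carbonyl group at C1 lies between two quaternary carbons and may not accept the phenol. In that case direct carbonyl reduction, heterolysis of the C2–C1' bond or hydrogenation of the alkene could take over. The fallback sets out from 18. LiAlH4 (THF, 0 °C) attacks from the C2-methyl face and gives the C1 alcohol F4, with its OH on the C10 side. HCl in MeOH removes the MOM groups and gives the tetraol F5. A catalytic strong acid (TfOH, CH2Cl2, −20 °C) then ionises C1–OH with homoallylic participation of the C6=C7 bond from the opposite face (i-steroid type). The ortho phenol closes the ring at C1 with net retention, and the route is rejoined at 19.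

Further compounds
F1 | step 3 | triethyl({1-[(6R)-6-methyl-3-(propan-2-ylidene)cyclohex-1-en-1-yl]cyclobutyl}oxy)silane | CC[Si](CC)(CC)OC1(CCC1)C2=CC(=C(C)C)CC[C@H]2C
F2 | step 3 | (5R,10R)-10-methyl-7-(propan-2-yl)spiro[4.5]dec-6-en-1-one | O=C1CCC[C@@]12C=C(C(C)C)CC[C@H]2C
F3 | step 6 | (2E,5R,10R)-2-{[2-hydroxy-4,6-bis(methoxymethoxy)phenyl]methylidene}-10-methyl-7-(propan-2-yl)spiro[4.5]dec-6-en-1-one | O=C1/C(=C/c2c(O)cc(OCOC)cc2OCOC)CC[C@@]13C=C(C(C)C)CC[C@H]3C
F4 | step 8 | (1R,2S,5R,10R)-2-{(1R)-1-[2-hydroxy-4,6-bis(methoxymethoxy)phenyl]-3-methylbutyl}-2,10-dimethyl-7-(propan-2-yl)spiro[4.5]dec-6-en-1-ol | CC(C)C[C@H]([C@]1(C)CC[C@]2([C@@H]1O)C=C(C(C)C)CC[C@H]2C)c1c(O)cc(OCOC)cc1OCOC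
F5 | step 8 | 2-{(1R)-1-[(1R,2S,5R,10R)-1-hydroxy-2,10-dimethyl-7-(propan-2-yl)spiro[4.5]dec-6-en-2-yl]-3-methylbutyl}benzene-1,3,5-triol | CC(C)C[C@H]([C@]1(C)CC[C@]2([C@@H]1O)C=C(C(C)C)CC[C@H]2C)c1c(O)cc(O)cc1O
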